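**Retrosynthetic overview**

1. The target comes from selective O-acetylation of a hydroquinone, which comes from reductive ketone–acetone coupling (isopropylidene) of a C-2 keto acid, itself derived from a tricyclic δ-lactone.
2. The lactone comes from one hydrogen-atom-transfer-initiated radical bicyclisation of an acyclic triene: the C-5 radical attacks C-4a (ring B), then the C-8a radical attacks C-1 of a cyclic enol lactone (ring A). Rings form in the order B, then A.
3. The enol lactone comes from a 5-oxo acid, made by retro-Claisen opening of a 2-allylated cyclohexane-1,3-dione (E allylic alcohol + cyclohexane-1,3-dione).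
4. The E trisubstituted alkene comes from carboalumination of a terminal alkyne; the arylmethyl-substituted 1,1-disubstituted alkene comes from aromatic Claisen rearrangement of an o-cresol allyl ether.
5. The C-6 methyl stereocentre comes from copper-catalysed asymmetric conjugate addition of a butynyl Grignard reagent to methyl crotonate.

Assumption: the C-trimethylsilyl group of 1 is a protecting group (removed in step 3), so 1 counts as 4-bromobut-1-yne with five non-hydrogen atoms.

Numbering note: ring positions follow the decahydronaphthalene name of the target (C-1 propanoic acid chain, C-2 isopropylidene, C-4a and C-8a ring fusion, C-5 arylmethyl and methyl, C-6 methyl). Ring A is C-1 to C-4; ring B is C-5 to C-8.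

**Step 1**
Reactants: 1 (4-bromobut-1-yn-1-yl)trimethylsilane; 2 methyl (2E)-but-2-enoate
Product: 4 methyl (3R)-3-methyl-7-(trimethylsilyl)hept-6-ynoate, via Grignard reagent 3 (not isolated)
Conditions: Mg, Et2O, 35 °C; then 2, CuBr·SMe2 (5 mol %), 1-[2-(diphenylphosphino)ferrocenyl]ethyldicyclohexylphosphine (6 mol %, the enantiomer that gives 3R), t-BuOMe, −75 °C
Reagents that add atoms: none
Why: Feringa-type copper-catalysed asymmetric conjugate addition of a primary alkyl Grignard reagent to a crotonate, in which the chiral ferrocenyl diphosphine–copper complex selects the enoate face and sets C-3 (R), the only stereocentre made before the key step.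

**Step 2**
Reactants: 4 methyl (3R)-3-methyl-7-(trimethylsilyl)hept-6-ynoate
Product: 7 methyl (3R)-3-methyl-2-methylidene-7-(trimethylsilyl)hept-6-ynoate, via Mannich base 5 (not isolated), via ammonium iodide 6 (not isolated)
Conditions: LiN(i-Pr)2, THF, −78 °C; CH2=NMe2+ I−, −78 → 23 °C; MeI, MeOH, 23 °C; DBU, CH2Cl2, 23 °C
Reagents that add atoms: dimethylmethylideneammonium iodide, C=[N+](C)C.[I-]
Why: Ester-enolate Mannich reaction followed by quaternisation and Hofmann-type elimination gives the α-methylene ester, and the C-3 stereocentre (β to the ester) is not touched.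

**Step 3**
Reactants: 7 methyl (3R)-3-methyl-2-methylidene-7-(trimethylsilyl)hept-6-ynoate
Product: 9 (3R)-3-methyl-2-methylidenehept-6-yn-1-ol, via silyl alkynol 8 (not isolated)
Conditions: i-Bu2AlH, CH2Cl2, −78 °C; then MeOH, K2CO3 (cat.), 23 °C
Reagents that add atoms: none
Why: 1,2-Reduction of the conjugated ester by the aluminium hydride, then base-catalysed methanolysis of the alkynyl C–Si bond in the quench, with no stereocentre involved.

**Step 4**
Reactants: 9 (3R)-3-methyl-2-methylidenehept-6-yn-1-ol; 10 2-methylphenol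
Product: 11 1-methyl-2-{[(3R)-3-methyl-2-methylidenehept-6-yn-1-yl]oxy}benzene
Conditions: PPh3, DIAD, THF, 0 → 23 °C
Reagents that add atoms: none
Why: Mitsunobu etherification of a primary allylic alcohol with a phenol (direct and allylic displacement give the same ether for this 2-substituted allyl unit).

**Step 5**
Reactants: 11 1-methyl-2-{[(3R)-3-methyl-2-methylidenehept-6-yn-1-yl]oxy}benzene
Product: 12 2-methyl-6-[(3R)-3-methyl-2-methylidenehept-6-yn-1-yl]phenol
Conditions: PhNEt2, 190 °C
Reagents that add atoms: none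
Why: Aromatic Claisen rearrangement to the only free ortho position, then tautomerisation, puts the CH2 between the arene and the 1,1-disubstituted alkene without touching the stereocentre.

**Step 6**
Reactants: 12 2-methyl-6-[(3R)-3-methyl-2-methylidenehept-6-yn-1-yl]phenol
Product: 14 (2E,6R)-8-(2-hydroxy-3-methylphenyl)-3,6-dimethyl-7-methylideneoct-2-en-1-ol, via alkenylalane 13 (not isolated)
Conditions: AlMe3 (3.5 equiv), Cp2ZrCl2 (20 mol %), CH2Cl2, 0 → 23 °C; then n-BuLi, THF, −78 °C; (CH2O)n, −78 → 23 °C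
Reagents that add atoms: trimethylaluminium, C[Al](C)C; paraformaldehyde (as formaldehyde), C=O
Why: Negishi zirconium-catalysed carboalumination adds Me and Al syn across the terminal alkyne, which fixes the E trisubstituted alkene, and the alanate is hydroxymethylated with retention.

**Step 7**
Reactants: 14 (2E,6R)-8-(2-hydroxy-3-methylphenyl)-3,6-dimethyl-7-methylideneoct-2-en-1-ol; 15 cyclohexane-1,3-dione
Product: 16 2-[(2E,6R)-8-(2-hydroxy-3-methylphenyl)-3,6-dimethyl-7-methylideneoct-2-en-1-yl]cyclohexane-1,3-dione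
Conditions: Pd(PPh3)4 (5 mol %), 15 (3 equiv), toluene/H2O, 60 °C
Reagents that add atoms: none
Why: Tsuji–Trost allylation with zerovalent palladium, in which the acidic dione ionises the allylic alcohol and attacks the primary terminus of the allyl complex with the E alkene kept.

**Step 8**
Reactants: 16 2-[(2E,6R)-8-(2-hydroxy-3-methylphenyl)-3,6-dimethyl-7-methylideneoct-2-en-1-yl]cyclohexane-1,3-dione
Product: 17 (8E,12R)-14-(2-hydroxy-3-methylphenyl)-9,12-dimethyl-13-methylidene-5-oxotetradec-8-enoic acid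
Conditions: 4 M NaOH, H2O/EtOH, reflux; then HCl
Reagents that add atoms: water, O
Why: Retro-Claisen (Stetter) cleavage of the 2-alkylated cyclic 1,3-diketone by hydroxide opens the ring to the 5-oxo acid, so the dione serves as a masked 5-oxohexanoic acid.

**Step 9**
Reactants: 17 (8E,12R)-14-(2-hydroxy-3-methylphenyl)-9,12-dimethyl-13-methylidene-5-oxotetradec-8-enoic acid
Product: 18 2-[(3R,6E)-3,6-dimethyl-2-methylidene-9-(2-oxo-3,4-dihydro-2H-pyran-6-yl)non-6-en-1-yl]-6-methylphenyl acetate
Conditions: Ac2O, NaOAc, 110 °C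
Reagents that add atoms: acetic anhydride, CC(=O)OC(C)=O
Why: Cyclodehydration through the mixed anhydride gives the thermodynamically preferred endocyclic six-membered enol lactone (ring oxygen held cis to the future side-chain carbon), and the same reagent acetylates the phenol, whose O–H would otherwise quench carbon radicals.

**Step 10**
Reactants: 18 2-[(3R,6E)-3,6-dimethyl-2-methylidene-9-(2-oxo-3,4-dihydro-2H-pyran-6-yl)non-6-en-1-yl]-6-methylphenyl acetate
Product: 19 δ-lactone of 3-[(1S,4aR,5S,6R,8aR)-5-(2-acetoxy-3-methylbenzyl)-2-hydroxy-5,6,8a-trimethyldecahydronaphthalen-1-yl]propanoic acid (C-2 epimer mixture)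
Conditions: Mn(dpm)3 [tris(2,2,6,6-tetramethylheptane-3,5-dionato)manganese] (20 mol %), PhSiH3 (slow addition), t-BuOOH, i-PrOH/hexane, 22 °C, 0.01 M
Reagents that add atoms: none
Why: Proposed new method: a manganese hydride transfers a hydrogen atom to the 1,1-disubstituted alkene (the most reactive of the three) to give the tertiary C-5 radical, which closes ring B by 6-endo attack on C-4a of the E alkene, and the resulting C-8a radical closes ring A by 6-endo attack on C-1 of the enol lactone to give an α-acyloxy radical that takes a second hydrogen atom; a chair–chair transition state with the C-6 methyl equatorial should set C-5 (arylmethyl equatorial, methyl axial), C-4a and C-8a (trans fusion) and C-1 (side-chain carbon equatorial because the ring alkene holds it trans to C-3), and the closest known reactions are Shenvi's manganese/silane hydrogen-atom-transfer reductions with radical cyclisation and iron- or manganese-hydride-initiated radical polyene bicyclisations.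

**Step 11**
Reactants: 19 δ-lactone of 3-[(1S,4aR,5S,6R,8aR)-5-(2-acetoxy-3-methylbenzyl)-2-hydroxy-5,6,8a-trimethyldecahydronaphthalen-1-yl]propanoic acid
Product: 21 3-[(1S,4aR,5S,6R,8aR)-2-hydroxy-5,6,8a-trimethyl-5-[(5-methyl-3,6-dioxocyclohexa-1,4-dien-1-yl)methyl]decahydronaphthalen-1-yl]propanoic acid (C-2 epimer mixture), via hydroxy acid 20 (not isolated)
Conditions: LiOH, THF/H2O, 23 °C; then HCl to pH 7, KH2PO4/K2HPO4 buffer, K2NO(SO3)2, 0 → 23 °C
Reagents that add atoms: water, O; potassium nitrosodisulfonate, [K+].[K+].[O]N(S(=O)(=O)[O-])S(=O)(=O)[O-]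
Why: Saponification of the lactone and the aryl acetate, then Teuber oxidation of the para-unsubstituted 2,6-dialkylphenol by the nitroxide radical to the para-quinone while the hydroxy acid is held as its carboxylate and cannot relactonise.

**Step 12**
Reactants: 21 3-[(1S,4aR,5S,6R,8aR)-2-hydroxy-5,6,8a-trimethyl-5-[(5-methyl-3,6-dioxocyclohexa-1,4-dien-1-yl)methyl]decahydronaphthalen-1-yl]propanoic acid
Product: 22 3-[(1S,4aR,5S,6R,8aR)-5,6,8a-trimethyl-5-[(5-methyl-3,6-dioxocyclohexa-1,4-dien-1-yl)methyl]-2-oxodecahydronaphthalen-1-yl]propanoic acid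
Conditions: CrO3, H2SO4, acetone/H2O, 0 °C
Reagents that add atoms: none
Why: Jones oxidation of the secondary alcohol is faster than relactonisation and leaves the quinone alone, and the C-1 side chain is already the more stable equatorial epimer next to the new ketone, so enolisation does not change it.

**Step 13**
Reactants: 22 3-[(1S,4aR,5S,6R,8aR)-5,6,8a-trimethyl-5-[(5-methyl-3,6-dioxocyclohexa-1,4-dien-1-yl)methyl]-2-oxodecahydronaphthalen-1-yl]propanoic acid; 23 acetone
Product: 24 3-[(1S,4aR,5S,6R,8aR)-5-(2,5-dihydroxy-3-methylbenzyl)-5,6,8a-trimethyl-2-(propan-2-ylidene)decahydronaphthalen-1-yl]propanoic acid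
Conditions: TiCl4, Zn, pyridine, THF, reflux; then 22 and 23 (10 equiv), reflux; work-up under argon
Reagents that add atoms: none
Why: McMurry cross-coupling with low-valent titanium joins the ring ketone and excess acetone to the tetrasubstituted isopropylidene alkene with no regiochemical ambiguity, and the reducing medium converts the quinone to the hydroquinone in the same pot.

**Step 14**
Reactants: 24 3-[(1S,4aR,5S,6R,8aR)-5-(2,5-dihydroxy-3-methylbenzyl)-5,6,8a-trimethyl-2-(propan-2-ylidene)decahydronaphthalen-1-yl]propanoic acid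
Product: 25 3-[(1S,4aR,5S,6R,8aR)-5-{[5-(acetyloxy)-2-hydroxy-3-methylphenyl]methyl}-5,6,8a-trimethyl-2-(propan-2-ylidene)decahydronaphthalen-1-yl]propanoic acid (CNP0144688.2)
Conditions: Ac2O (1.1 equiv), pyridine, CH2Cl2, −20 → 0 °C; aq. NaHCO3 work-up
Reagents that add atoms: acetic anhydride, CC(=O)OC(C)=O
Why: Site-selective acylation, because the hydroxyl flanked by two ring hydrogens reacts much faster than the one between the methyl and the neopentyl-type benzyl group, and any mixed anhydride at the acid is hydrolysed on work-up.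

**Compound list**

1 | (4-bromobut-1-yn-1-yl)trimethylsilane | C[Si](C)(C)C#CCCBr | starting material
2 | methyl (2E)-but-2-enoate | C/C=C/C(=O)OC | starting material
3 | [4-(trimethylsilyl)but-3-yn-1-yl]magnesium bromide | C[Si](C)(C)C#CCC[Mg]Br | intermediate
4 | methyl (3R)-3-methyl-7-(trimethylsilyl)hept-6-ynoate | COC(=O)C[C@H](C)CCC#C[Si](C)(C)C | intermediate
5 | methyl (3R)-2-[(dimethylamino)methyl]-3-methyl-7-(trimethylsilyl)hept-6-ynoate (C-2 epimers) | COC(=O)C(CN(C)C)[C@H](C)CCC#C[Si](C)(C)C | intermediate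
6 | [(3R)-2-(methoxycarbonyl)-3-methyl-7-(trimethylsilyl)hept-6-yn-1-yl]trimethylammonium iodide | COC(=O)C(C[N+](C)(C)C)[C@H](C)CCC#C[Si](C)(C)C.[I-] | intermediate
7 | methyl (3R)-3-methyl-2-methylidene-7-(trimethylsilyl)hept-6-ynoate | COC(=O)C(=C)[C@H](C)CCC#C[Si](C)(C)C | intermediate
8 | (3R)-3-methyl-2-methylidene-7-(trimethylsilyl)hept-6-yn-1-ol | OCC(=C)[C@H](C)CCC#C[Si](C)(C)C | intermediate
9 | (3R)-3-methyl-2-methylidenehept-6-yn-1-ol | OCC(=C)[C@H](C)CCC#C | intermediate
10 | 2-methylphenol | Cc1ccccc1O | starting material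
11 | 1-methyl-2-{[(3R)-3-methyl-2-methylidenehept-6-yn-1-yl]oxy}benzene | Cc1ccccc1OCC(=C)[C@H](C)CCC#C | intermediate
12 | 2-methyl-6-[(3R)-3-methyl-2-methylidenehept-6-yn-1-yl]phenol | Cc1cccc(CC(=C)[C@H](C)CCC#C)c1O | intermediate
13 | dimethylaluminium 2-[(3R,6E)-7-(dimethylalumanyl)-3,6-dimethyl-2-methylidenehept-6-en-1-yl]-6-methylphenoxide | Cc1cccc(CC(=C)[C@H](C)CC/C(C)=C/[Al](C)C)c1O[Al](C)C | intermediate
14 | (2E,6R)-8-(2-hydroxy-3-methylphenyl)-3,6-dimethyl-7-methylideneoct-2-en-1-ol | Cc1cccc(CC(=C)[C@H](C)CC/C(C)=C/CO)c1O | intermediate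
15 | cyclohexane-1,3-dione | O=C1CCCC(=O)C1 | starting material
16 | 2-[(2E,6R)-8-(2-hydroxy-3-methylphenyl)-3,6-dimethyl-7-methylideneoct-2-en-1-yl]cyclohexane-1,3-dione | Cc1cccc(CC(=C)[C@H](C)CC/C(C)=C/CC2C(=O)CCCC2=O)c1O | intermediate
17 | (8E,12R)-14-(2-hydroxy-3-methylphenyl)-9,12-dimethyl-13-methylidene-5-oxotetradec-8-enoic acid | Cc1cccc(CC(=C)[C@H](C)CC/C(C)=C/CCC(=O)CCCC(=O)O)c1O | intermediate
18 | 2-[(3R,6E)-3,6-dimethyl-2-methylidene-9-(2-oxo-3,4-dihydro-2H-pyran-6-yl)non-6-en-1-yl]-6-methylphenyl acetate | Cc1cccc(CC(=C)[C@H](C)CC/C(C)=C/CCC2=CCCC(=O)O2)c1OC(C)=O | intermediate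
19 | δ-lactone of 3-[(1S,4aR,5S,6R,8aR)-5-(2-acetoxy-3-methylbenzyl)-2-hydroxy-5,6,8a-trimethyldecahydronaphthalen-1-yl]propanoic acid (trans-decalin; C-2 epimer mixture, centre left open) | Cc1cccc(C[C@]2(C)[C@H]3CCC4OC(=O)CC[C@H]4[C@]3(C)CC[C@H]2C)c1OC(C)=O | intermediate
20 | 3-[(1S,4aR,5S,6R,8aR)-2-hydroxy-5-(2-hydroxy-3-methylbenzyl)-5,6,8a-trimethyldecahydronaphthalen-1-yl]propanoic acid (C-2 epimers) | Cc1cccc(C[C@]2(C)[C@H]3CCC(O)[C@@H](CCC(=O)O)[C@]3(C)CC[C@H]2C)c1O | intermediate
21 | 3-[(1S,4aR,5S,6R,8aR)-2-hydroxy-5,6,8a-trimethyl-5-[(5-methyl-3,6-dioxocyclohexa-1,4-dien-1-yl)methyl]decahydronaphthalen-1-yl]propanoic acid (C-2 epimers) | CC1=CC(=O)C=C(C[C@]2(C)[C@H]3CCC(O)[C@@H](CCC(=O)O)[C@]3(C)CC[C@H]2C)C1=O | intermediate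
22 | 3-[(1S,4aR,5S,6R,8aR)-5,6,8a-trimethyl-5-[(5-methyl-3,6-dioxocyclohexa-1,4-dien-1-yl)methyl]-2-oxodecahydronaphthalen-1-yl]propanoic acid | CC1=CC(=O)C=C(C[C@]2(C)[C@H]3CCC(=O)[C@@H](CCC(=O)O)[C@]3(C)CC[C@H]2C)C1=O | intermediate
23 | acetone | CC(C)=O | starting material
24 | 3-[(1S,4aR,5S,6R,8aR)-5-(2,5-dihydroxy-3-methylbenzyl)-5,6,8a-trimethyl-2-(propan-2-ylidene)decahydronaphthalen-1-yl]propanoic acid | Cc1cc(O)cc(C[C@]2(C)[C@H]3CCC(=C(C)C)[C@@H](CCC(=O)O)[C@]3(C)CC[C@H]2C)c1O | intermediate
25 | 3-[(1S,4aR,5S,6R,8aR)-5-{[5-(acetyloxy)-2-hydroxy-3-methylphenyl]methyl}-5,6,8a-trimethyl-2-(propan-2-ylidene)decahydronaphthalen-1-yl]propanoic acid | CC(=O)Oc1cc(C)c(O)c(C[C@]2(C)[C@H]3CCC(=C(C)C)[C@@H](CCC(=O)O)[C@]3(C)CC[C@H]2C)c1 | target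

**Step count and risks**

Total step count: 14. Longest linear sequence: 14 steps (from 1).

Three steps most likely to fail:

Step 10 (radical bicyclisation). The risks are reduction of the first radical before it cyclises, modest selectivity at C-5 (methyl and arylmethyl have similar size on a planar radical), and slow attack on the enol lactone. The fallback sets out from 18 and comes back at 22, and closes the rings through cations instead of radicals. Hydrogen-atom transfer from a cobalt hydride with oxidation of the tertiary radical ([N,N′-bis(3,5-di-tert-butylsalicylidene)cyclohexane-1,2-diaminato]cobalt, N-fluoro-2,4,6-trimethylpyridinium triflate, (Me2SiH)2O, (CF3)2CHOH, 0 °C) gives the C-5 cation; the polyene cyclises with the enol lactone as the terminating nucleophile. Water in the work-up opens the acyloxycarbenium ion to the keto acid aryl acetate 3-[(1S,4aR,5S,6R,8aR)-5-(2-acetoxy-3-methylbenzyl)-5,6,8a-trimethyl-2-oxodecahydronaphthalen-1-yl]propanoic acid F1. LiOH in THF/H2O then removes the aryl acetate to give the keto acid phenol 3-[(1S,4aR,5S,6R,8aR)-5-(2-hydroxy-3-methylbenzyl)-5,6,8a-trimethyl-2-oxodecahydronaphthalen-1-yl]propanoic acid F2, and K2NO(SO3)2 in phosphate buffer oxidises the phenol to the quinone 22.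

Step 13 (cross-coupling of a hindered ketone with acetone beside a free acid and a quinone). The fallback sets out from 22 and comes back at 24, and replaces reductive carbonyl coupling by addition and ionic reductive transposition. Na2S2O4 in EtOAc/H2O reduces the quinone to the hydroquinone keto acid 3-[(1S,4aR,5S,6R,8aR)-5-(2,5-dihydroxy-3-methylbenzyl)-5,6,8a-trimethyl-2-oxodecahydronaphthalen-1-yl]propanoic acid F3. Excess CH2=C(CH3)MgBr with CeCl3 in THF at −78 °C adds to the ketone, and acidic work-up closes the tertiary allylic lactone, the δ-lactone of 3-[(1S,4aR,5S,6R,8aR)-5-(2,5-dihydroxy-3-methylbenzyl)-2-hydroxy-5,6,8a-trimethyl-2-(prop-1-en-2-yl)decahydronaphthalen-1-yl]propanoic acid F4. Et3SiH and BF3·OEt2 in CH2Cl2 at −78 °C ionise the allylic C–O bond and deliver hydride to the terminal CH2 of the allyl cation, which gives the isopropylidene acid 24 and frees the carboxylic acid in the same event.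

Step 7 (direct palladium allylation with an unactivated, prenyl-type allylic alcohol; risks are E/Z scrambling, double allylation and phenol allylation). The fallback sets out from 14 and comes back at 16, and uses a classical enolate alkylation. CBr4 and PPh3 in CH2Cl2 at 0 °C give the allylic bromide 2-[(3R,6E)-8-bromo-3,6-dimethyl-2-methylideneoct-6-en-1-yl]-6-methylphenol F5. F5 then C-alkylates 15 (3 equiv) with KOH (1 equiv per dione) in H2O/acetone at 23 °C; only the dione (pKa about 5) is deprotonated, so the phenol stays free, and the product is 16.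

**Further compounds**

F1 | step 10 | 3-[(1S,4aR,5S,6R,8aR)-5-(2-acetoxy-3-methylbenzyl)-5,6,8a-trimethyl-2-oxodecahydronaphthalen-1-yl]propanoic acid | Cc1cccc(C[C@]2(C)[C@H]3CCC(=O)[C@@H](CCC(=O)O)[C@]3(C)CC[C@H]2C)c1OC(C)=O
F2 | step 10 | 3-[(1S,4aR,5S,6R,8aR)-5-(2-hydroxy-3-methylbenzyl)-5,6,8a-trimethyl-2-oxodecahydronaphthalen-1-yl]propanoic acid | Cc1cccc(C[C@]2(C)[C@H]3CCC(=O)[C@@H](CCC(=O)O)[C@]3(C)CC[C@H]2C)c1O
F3 | step 13 | 3-[(1S,4aR,5S,6R,8aR)-5-(2,5-dihydroxy-3-methylbenzyl)-5,6,8a-trimethyl-2-oxodecahydronaphthalen-1-yl]propanoic acid | Cc1cc(O)cc(C[C@]2(C)[C@H]3CCC(=O)[C@@H](CCC(=O)O)[C@]3(C)CC[C@H]2C)c1O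
F4 | step 13 | δ-lactone of 3-[(1S,4aR,5S,6R,8aR)-5-(2,5-dihydroxy-3-methylbenzyl)-2-hydroxy-5,6,8a-trimethyl-2-(prop-1-en-2-yl)decahydronaphthalen-1-yl]propanoic acid (C-2 epimers) | Cc1cc(O)cc(C[C@]2(C)[C@H]3CCC4(C(C)=C)OC(=O)CC[C@H]4[C@]3(C)CC[C@H]2C)c1O
F5 | step 7 | 2-[(3R,6E)-8-bromo-3,6-dimethyl-2-methylideneoct-6-en-1-yl]-6-methylphenol | Cc1cccc(CC(=C)[C@H](C)CC/C(C)=C/CBr)c1O
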